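**Retrosynthetic overview**

1. The diester is cut at both C6–O bonds: double Mitsunobu inversion joins diacid 20 (four steps from geranyl acetate) to two molecules of the C6-epimeric amino alcohol 15. Locants follow cyclopenta[c]pyridine numbering: C1, N2, C3, C4, C4a, C5, C6, C7, C7a.
2. 15 comes from ketone 14 (C7 equilibrated, C6 reduced), and 14 from all-cis hydrogenation of N-methylpyridinium 10, which sets C4, C4a and C7a from the face opposite the cis C6-silyloxy/C7-methyl pair.
3. Key disconnection: the six-membered aza ring (N2, C1, C3, C4, C4a, C7a) is made by ring expansion of the five-membered oxazole of 7 (O1, C2, N3, C4, C5). Intramolecular [4+2] addition to the propenyl group is followed by loss of the ring oxygen as water, and the same step closes the cyclopentane (C4a, C5, C6, C7, C7a).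
4. Enabling feature: the oxazole 2-azadiene C2=N3–C4=C5 sits three sp3 atoms (C7, C6, C5) from the C4a=C4 alkene, so oxazole C5 becomes C7a and oxazole C2 becomes C3. Each alkene carbon carries one H, which lets the O bridge between C3 and C7a leave as water.
5. Ring order: oxazole (step 5), then cyclopentane and pyridine together (step 6), then piperidine by saturation (step 8). 7 comes from ethyl (3R)-4-chloro-3-hydroxybutanoate by epoxide opening, anti-selective methylation and isocyanide condensation.

Key step: step 6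

Remark: commercial prop-1-enylmagnesium bromide is an E/Z mixture; both alkene carbons become aromatic carbons in step 6, so the geometry has no consequence and 3–7 are written as the E isomers.

**Route**

Step 1
Reactants: 1 ethyl (3R)-4-chloro-3-hydroxybutanoate
Product: 2 ethyl 2-[(2R)-oxiran-2-yl]acetate
Conditions: Ag2O (1.0 equiv), 1,2-dimethoxyethane, 60 °C, dark
Reagents that add atoms: none
Why: Silver-assisted intramolecular Williamson etherification should close the epoxide without free alkoxide base, so the epoxy ester is not opened to the 4-hydroxycrotonate, and C3 is untouched (R retained).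

Step 2
Reactants: 2 ethyl 2-[(2R)-oxiran-2-yl]acetate
Product: 3 ethyl (3S,5E)-3-hydroxyhept-5-enoate
Conditions: CH3CH=CHMgBr (1.5 equiv), CuI (10 mol %), THF, −40 °C; H2O work-up
Reagents that add atoms: prop-1-enylmagnesium bromide, C/C=C/[Mg]Br
Why: Copper-catalysed SN2 opening of a terminal epoxide by a Grignard reagent should occur at the CH2 terminus faster than addition to the ester at this temperature, so the carbinol centre is kept (its descriptor becomes S only through the change in priorities).

Step 3
Reactants: 3 ethyl (3S,5E)-3-hydroxyhept-5-enoate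
Product: 4 ethyl (2S,3S,5E)-3-hydroxy-2-methylhept-5-enoate
Conditions: LiN(i-Pr)2 (2.2 equiv), THF, −50 to −20 °C; then MeI, DMPU, −78 to −20 °C
Reagents that add atoms: iodomethane, CI
Why: Fráter–Seebach alkylation: the chelated lithium alkoxide–enolate dianion should be methylated on the face away from the C3 substituent, which sets C2 as S (anti to the hydroxyl).

Step 4
Reactants: 4 ethyl (2S,3S,5E)-3-hydroxy-2-methylhept-5-enoate
Product: 5 ethyl (2S,3S,5E)-3-[(tert-butyldimethylsilyl)oxy]-2-methylhept-5-enoate
Conditions: TBSCl, imidazole, DMF, rt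
Reagents that add atoms: tert-butyldimethylsilyl chloride, CC(C)(C)[Si](C)(C)Cl
Why: Standard silylation of a secondary alcohol; the bulky silyl ether prevents alkoxide-driven retro-aldol cleavage in step 5 and later shields one face of the bicycle in step 8.

Step 5
Reactants: 5 ethyl (2S,3S,5E)-3-[(tert-butyldimethylsilyl)oxy]-2-methylhept-5-enoate
Product: 7 5-[(2S,3S,5E)-3-[(tert-butyldimethylsilyl)oxy]hept-5-en-2-yl]-1,3-oxazole, via isocyano ketone 6 (not isolated)
Conditions: CH3NC (2.5 equiv), n-BuLi (2.5 equiv), THF, −78 °C; then 5, −78 to 0 °C; AcOH quench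
Reagents that add atoms: methyl isocyanide, C[N+]#[C-]
Why: Schöllkopf oxazole synthesis: LiCH2NC is C-acylated by the ester to isocyano ketone 6, whose enolate (formed by the second equivalent) should close through oxygen onto the isocyanide carbon to give the 5-substituted oxazole, the CH(CH3) centre being spared because the isocyanomethylene protons are far more acidic.

Step 6
Reactants: 7 5-[(2S,3S,5E)-3-[(tert-butyldimethylsilyl)oxy]hept-5-en-2-yl]-1,3-oxazole
Product: 9 (6S,7R)-6-[(tert-butyldimethylsilyl)oxy]-4,7-dimethyl-6,7-dihydro-5H-cyclopenta[c]pyridine, via oxygen-bridged cycloadduct 8 (not isolated)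
Conditions: o-dichlorobenzene (0.02 M), 1,5-diazabicyclo[4.3.0]non-5-ene (DBN, 1.0 equiv), 180 °C, sealed tube
Reagents that add atoms: none
Why: The oxazole acts as a 2-azadiene (C2=N3–C4=C5) and adds across the tethered propenyl alkene in a thermal intramolecular [4+2] cycloaddition to the oxygen-bridged adduct 8, whose O bridge then opens and leaves as water with the two hydrogens of the former alkene carbons (DBN assisting), so the five-membered oxazole is expanded to the six-membered pyridine (four oxazole atoms kept, two alkene carbons inserted, oxygen extruded). The closest known reaction type is the intramolecular oxazole–olefin Diels–Alder reaction (Kondrat'eva pyridine synthesis), established for 5-(alk-4-enyl)oxazoles giving 6,7-dihydro-5H-cyclopenta[c]pyridines. The cyclopentane closes in the fused mode through the bond from oxazole C5 to the proximal alkene carbon (three-atom tether, five-membered ring), and the six-membered ring closes through the second σ bond from oxazole C2 to the distal, methyl-bearing alkene carbon. No new stereocentre survives aromatisation, so the four transient centres of 8 and the alkene geometry are irrelevant, while C6 and C7 are spectators that are not acidified and should not epimerise. The regiochemistry needed (methyl at C4, fusion at C4a–C7a) is fixed by the tether length, which allows only the fused orientation, and the outcome is secured because an alkene adduct, unlike an alkyne adduct, cannot lose a nitrile by retro-cycloaddition and can aromatise only by loss of water.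

Step 7
Reactants: 9 (6S,7R)-6-[(tert-butyldimethylsilyl)oxy]-4,7-dimethyl-6,7-dihydro-5H-cyclopenta[c]pyridine
Product: 10 (6S,7R)-6-[(tert-butyldimethylsilyl)oxy]-2,4,7-trimethyl-6,7-dihydro-5H-cyclopenta[c]pyridin-2-ium iodide
Conditions: MeI (3 equiv), acetone, 40 °C
Reagents that add atoms: iodomethane, CI
Why: Menshutkin N-alkylation at the pyridine nitrogen, the only nucleophilic site, installs the N-methyl group and activates the ring for hydrogenation.

Step 8
Reactants: 10 (6S,7R)-6-[(tert-butyldimethylsilyl)oxy]-2,4,7-trimethyl-6,7-dihydro-5H-cyclopenta[c]pyridin-2-ium iodide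
Product: 11 (4R,4aS,6S,7R,7aR)-6-[(tert-butyldimethylsilyl)oxy]-2,4,7-trimethyloctahydro-1H-cyclopenta[c]pyridine
Conditions: H2 (5 atm), PtO2 (10 mol %), MeOH, rt; then aq NaOH
Reagents that add atoms: none
Why: Heterogeneous hydrogenation of the pyridinium ring on platinum should deliver all hydrogens from the adsorbed face, which is the face opposite the cis-disposed C6 silyloxy and C7 methyl groups, so C4 (R), C4a (S) and C7a (R) are set together with H4, H4a and H7a mutually cis.

Step 9
Reactants: 11 (4R,4aS,6S,7R,7aR)-6-[(tert-butyldimethylsilyl)oxy]-2,4,7-trimethyloctahydro-1H-cyclopenta[c]pyridine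
Product: 12 (4R,4aS,6S,7R,7aR)-2,4,7-trimethyloctahydro-1H-cyclopenta[c]pyridin-6-ol
Conditions: aq HCl (2 M), THF, rt; then aq NaOH
Reagents that add atoms: none
Why: Acidic hydrolysis of the silyl ether proceeds on the protonated amine without touching any stereocentre.

Step 10
Reactants: 12 (4R,4aS,6S,7R,7aR)-2,4,7-trimethyloctahydro-1H-cyclopenta[c]pyridin-6-ol
Product: 14 (4R,4aS,7S,7aR)-2,4,7-trimethyloctahydro-6H-cyclopenta[c]pyridin-6-one, via 7-epi ketone 13 (not isolated)
Conditions: (COCl)2, DMSO, CH2Cl2, −78 °C; Et3N, −78 to 0 °C; then DBU (0.5 equiv), rt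
Reagents that add atoms: none
Why: Swern oxidation tolerates the tertiary amine and gives ketone 13 with the C7 methyl still cis to the C7a–C1 bond, and base-mediated enolisation at C7 (the only epimerisable centre) should then equilibrate it to the isomer with the methyl on the convex face, trans to C1, which sets C7 as S.

Step 11
Reactants: 14 (4R,4aS,7S,7aR)-2,4,7-trimethyloctahydro-6H-cyclopenta[c]pyridin-6-one
Product: 15 (4R,4aS,6S,7S,7aR)-2,4,7-trimethyloctahydro-1H-cyclopenta[c]pyridin-6-ol
Conditions: NaBH4, MeOH, −40 °C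
Reagents that add atoms: none
Why: Borohydride should attack the cyclopentanone from the convex face, away from the cis-fused piperidine ring and in line with the preference of small hydrides for the trans-2-methylcyclopentanol, which places the C6 hydroxyl on the concave face (S), trans to the C7 methyl.

Step 12
Reactants: 16 geranyl acetate, (2E)-3,7-dimethylocta-2,6-dien-1-yl acetate
Product: 17 (2E,6E)-8-hydroxy-3,7-dimethylocta-2,6-dien-1-yl acetate
Conditions: SeO2 (0.1 equiv), t-BuOOH (3 equiv), salicylic acid (0.1 equiv), CH2Cl2, rt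
Reagents that add atoms: tert-butyl hydroperoxide, CC(C)(C)OO
Why: Allylic oxidation by SeO2 (ene reaction followed by [2,3]-sigmatropic shift, turned over by t-BuOOH) should attack the (E)-methyl group of the electron-rich terminal trisubstituted alkene and leave the allylic acetate terminus alone, which fixes the 6E geometry.

Step 13
Reactants: 17 (2E,6E)-8-hydroxy-3,7-dimethylocta-2,6-dien-1-yl acetate
Product: 18 (2E,6E)-2,6-dimethylocta-2,6-diene-1,8-diol
Conditions: K2CO3 (0.2 equiv), MeOH, rt
Reagents that add atoms: none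
Why: Base-catalysed transesterification removes the acetate as methyl acetate without affecting either alkene.

Step 14
Reactants: 18 (2E,6E)-2,6-dimethylocta-2,6-diene-1,8-diol
Product: 19 (2E,6E)-2,6-dimethylocta-2,6-dienedial
Conditions: TEMPO (0.1 equiv), PhI(OAc)2 (2.3 equiv), CH2Cl2, rt
Reagents that add atoms: none
Why: Oxoammonium-mediated oxidation of both allylic alcohols stops at the enal stage under anhydrous conditions and does not isomerise the E double bonds.

Step 15
Reactants: 19 (2E,6E)-2,6-dimethylocta-2,6-dienedial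
Product: 20 (2E,6E)-2,6-dimethylocta-2,6-dienedioic acid
Conditions: NaClO2, NaH2PO4, 2-methylbut-2-ene, t-BuOH/H2O, rt
Reagents that add atoms: sodium chlorite, [Na+].[O-]Cl=O
Why: Pinnick oxidation converts both enals into the acids, the hypochlorite scavenger protecting the trisubstituted alkenes.

Step 16
Reactants: 15 (4R,4aS,6S,7S,7aR)-2,4,7-trimethyloctahydro-1H-cyclopenta[c]pyridin-6-ol (2.2 equiv); 20 (2E,6E)-2,6-dimethylocta-2,6-dienedioic acid (1.0 equiv)
Product: 21 bis[(4R,4aS,6R,7S,7aR)-2,4,7-trimethyloctahydro-1H-cyclopenta[c]pyridin-6-yl] (2E,6E)-2,6-dimethylocta-2,6-dienedioate (CNP0240822.3)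
Conditions: PPh3 (3 equiv), DIAD (3 equiv), THF, 0 °C to rt
Reagents that add atoms: none
Why: Mitsunobu esterification: each carboxylate of 20 should displace the oxyphosphonium group at C6 of one molecule of 15 with inversion (S to R), and because the acids are never turned into acyl electrophiles the position and E geometry of both enoate double bonds are not put at risk.

**Compound list**

1 | ethyl (3R)-4-chloro-3-hydroxybutanoate | CCOC(=O)C[C@@H](O)CCl | starting material
2 | ethyl 2-[(2R)-oxiran-2-yl]acetate | CCOC(=O)C[C@@H]1CO1 | intermediate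
3 | ethyl (3S,5E)-3-hydroxyhept-5-enoate | CCOC(=O)C[C@@H](O)C/C=C/C | intermediate
4 | ethyl (2S,3S,5E)-3-hydroxy-2-methylhept-5-enoate | CCOC(=O)[C@@H](C)[C@@H](O)C/C=C/C | intermediate
5 | ethyl (2S,3S,5E)-3-[(tert-butyldimethylsilyl)oxy]-2-methylhept-5-enoate | CCOC(=O)[C@@H](C)[C@@H](O[Si](C)(C)C(C)(C)C)C/C=C/C | intermediate
6 | (3S,4S,6E)-4-[(tert-butyldimethylsilyl)oxy]-1-isocyano-3-methyloct-6-en-2-one | [C-]#[N+]CC(=O)[C@@H](C)[C@@H](O[Si](C)(C)C(C)(C)C)C/C=C/C | intermediate (not isolated)
7 | 5-[(2S,3S,5E)-3-[(tert-butyldimethylsilyl)oxy]hept-5-en-2-yl]-1,3-oxazole | o1cncc1[C@@H](C)[C@@H](O[Si](C)(C)C(C)(C)C)C/C=C/C | intermediate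
8 | 6-[(tert-butyldimethylsilyl)oxy]-4,7-dimethyl-3,4,4a,5,6,7-hexahydro-3,7a-epoxycyclopenta[c]pyridine (C6 and C7 configured as in 7; the four new centres are transient and unassigned) | C[C@H]1[C@@H](O[Si](C)(C)C(C)(C)C)CC2C(C)C3N=CC12O3 | intermediate (not isolated)
9 | (6S,7R)-6-[(tert-butyldimethylsilyl)oxy]-4,7-dimethyl-6,7-dihydro-5H-cyclopenta[c]pyridine | CC(C)(C)[Si](C)(C)O[C@H]1Cc2c(C)cncc2[C@H]1C | intermediate
10 | (6S,7R)-6-[(tert-butyldimethylsilyl)oxy]-2,4,7-trimethyl-6,7-dihydro-5H-cyclopenta[c]pyridin-2-ium iodide | CC(C)(C)[Si](C)(C)O[C@H]1Cc2c(C)c[n+](C)cc2[C@H]1C.[I-] | intermediate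
11 | (4R,4aS,6S,7R,7aR)-6-[(tert-butyldimethylsilyl)oxy]-2,4,7-trimethyloctahydro-1H-cyclopenta[c]pyridine | CC(C)(C)[Si](C)(C)O[C@H]1C[C@@H]2[C@@H](CN(C)C[C@@H]2C)[C@H]1C | intermediate
12 | (4R,4aS,6S,7R,7aR)-2,4,7-trimethyloctahydro-1H-cyclopenta[c]pyridin-6-ol | O[C@H]1C[C@@H]2[C@@H](CN(C)C[C@@H]2C)[C@H]1C | intermediate
13 | (4R,4aS,7R,7aR)-2,4,7-trimethyloctahydro-6H-cyclopenta[c]pyridin-6-one | O=C1C[C@@H]2[C@@H](CN(C)C[C@@H]2C)[C@H]1C | intermediate (not isolated)
14 | (4R,4aS,7S,7aR)-2,4,7-trimethyloctahydro-6H-cyclopenta[c]pyridin-6-one | O=C1C[C@@H]2[C@@H](CN(C)C[C@@H]2C)[C@@H]1C | intermediate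
15 | (4R,4aS,6S,7S,7aR)-2,4,7-trimethyloctahydro-1H-cyclopenta[c]pyridin-6-ol | O[C@H]1C[C@@H]2[C@@H](CN(C)C[C@@H]2C)[C@@H]1C | intermediate
16 | geranyl acetate, (2E)-3,7-dimethylocta-2,6-dien-1-yl acetate | CC(=O)OC/C=C(\C)CCC=C(C)C | starting material
17 | (2E,6E)-8-hydroxy-3,7-dimethylocta-2,6-dien-1-yl acetate | CC(=O)OC/C=C(\C)CC/C=C(\C)CO | intermediate
18 | (2E,6E)-2,6-dimethylocta-2,6-diene-1,8-diol | OC/C=C(\C)CC/C=C(\C)CO | intermediate
19 | (2E,6E)-2,6-dimethylocta-2,6-dienedial | O=C/C=C(\C)CC/C=C(\C)C=O | intermediate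
20 | (2E,6E)-2,6-dimethylocta-2,6-dienedioic acid | OC(=O)/C=C(\C)CC/C=C(\C)C(=O)O | intermediate
21 | bis[(4R,4aS,6R,7S,7aR)-2,4,7-trimethyloctahydro-1H-cyclopenta[c]pyridin-6-yl] (2E,6E)-2,6-dimethylocta-2,6-dienedioate | C/C(=C\C(=O)O[C@@H]1C[C@@H]2[C@@H](CN(C)C[C@@H]2C)[C@@H]1C)CC/C=C(\C)C(=O)O[C@@H]1C[C@@H]2[C@@H](CN(C)C[C@@H]2C)[C@@H]1C | target

**Step count and risks**

Total steps: 16 (steps 1–11 for the amino alcohol, steps 12–15 for the diacid, step 16 for the union).
Longest linear sequence: 12 steps (steps 1–11 and 16).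

Steps most likely to fail:

Step 6. The [4+2] addition to the unactivated 1,2-disubstituted alkene may be too slow, so that thermal decomposition or loss of the silyl ether outruns cycloaddition and aromatisation. The fallback sets out from 7 and comes back at 9. Cross-metathesis of 7 with methyl acrylate (second-generation Grubbs catalyst RuCl2(=CHPh)(PCy3)(H2IMes), CH2Cl2, 40 °C) should exchange the propenyl terminus for an acrylate and give methyl (2E,5S,6S)-5-[(tert-butyldimethylsilyl)oxy]-6-(1,3-oxazol-5-yl)hept-2-enoate F1. The electron-poor dienophile should then undergo the same intramolecular oxazole–olefin cycloaddition and dehydration below 150 °C (toluene, DBN) to give methyl (6S,7R)-6-[(tert-butyldimethylsilyl)oxy]-7-methyl-6,7-dihydro-5H-cyclopenta[c]pyridine-4-carboxylate F2. LiAlH4 (THF, −20 °C) should reduce the ester to [(6S,7R)-6-[(tert-butyldimethylsilyl)oxy]-7-methyl-6,7-dihydro-5H-cyclopenta[c]pyridin-4-yl]methanol F3. Mesylation (MsCl, Et3N, THF, 0 °C) to [(6S,7R)-6-[(tert-butyldimethylsilyl)oxy]-7-methyl-6,7-dihydro-5H-cyclopenta[c]pyridin-4-yl]methyl methanesulfonate F4, followed in the same flask by LiEt3BH, should replace the oxygen by hydrogen and deliver 9.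

Step 8. Facial discrimination may be incomplete, or partly reduced intermediates may leave the metal surface and return on the other face, which would erode the all-cis relationship, above all at C4. The fallback sets out from 9 and comes back at 11. The neutral pyridine 9 is hydrogenated before N-methylation over Rh2O3 (H2 5 atm, CF3CH2OH, 40 °C), a system that should saturate free pyridines in one residence on the metal, to give (4R,4aS,6S,7R,7aR)-6-[(tert-butyldimethylsilyl)oxy]-4,7-dimethyloctahydro-1H-cyclopenta[c]pyridine F5. Reductive methylation (aq HCHO, NaBH(OAc)3, ClCH2CH2Cl) should then give 11.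

Step 16. Substitution at C6, which is flanked by the C7 methyl, may lose to elimination of the oxyphosphonium intermediate or stop at the monoester. The fallback sets out from 14 and comes back at 21. Reduction of 14 with LiBH(s-Bu)3 (THF, −78 °C), which should attack anti to the adjacent methyl, gives the C6 epimer (4R,4aS,6R,7S,7aR)-2,4,7-trimethyloctahydro-1H-cyclopenta[c]pyridin-6-ol F6. Diacid 20 is activated by the Yamaguchi method (2,4,6-trichlorobenzoyl chloride, Et3N, THF) as (2E,6E)-2,6-dimethylocta-2,6-dienedioic bis(2,4,6-trichlorobenzoic) anhydride F7. With F6 (2.2 equiv) and DMAP in toluene, F7 should acylate both alcohols with retention and give 21.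

**Further compounds**

F1 | step 6 | methyl (2E,5S,6S)-5-[(tert-butyldimethylsilyl)oxy]-6-(1,3-oxazol-5-yl)hept-2-enoate | o1cncc1[C@@H](C)[C@@H](O[Si](C)(C)C(C)(C)C)C/C=C/C(=O)OC
F2 | step 6 | methyl (6S,7R)-6-[(tert-butyldimethylsilyl)oxy]-7-methyl-6,7-dihydro-5H-cyclopenta[c]pyridine-4-carboxylate | CC(C)(C)[Si](C)(C)O[C@H]1Cc2c(C(=O)OC)cncc2[C@H]1C
F3 | step 6 | [(6S,7R)-6-[(tert-butyldimethylsilyl)oxy]-7-methyl-6,7-dihydro-5H-cyclopenta[c]pyridin-4-yl]methanol | CC(C)(C)[Si](C)(C)O[C@H]1Cc2c(CO)cncc2[C@H]1C
F4 | step 6 | [(6S,7R)-6-[(tert-butyldimethylsilyl)oxy]-7-methyl-6,7-dihydro-5H-cyclopenta[c]pyridin-4-yl]methyl methanesulfonate | CC(C)(C)[Si](C)(C)O[C@H]1Cc2c(COS(C)(=O)=O)cncc2[C@H]1C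
F5 | step 8 | (4R,4aS,6S,7R,7aR)-6-[(tert-butyldimethylsilyl)oxy]-4,7-dimethyloctahydro-1H-cyclopenta[c]pyridine | CC(C)(C)[Si](C)(C)O[C@H]1C[C@@H]2[C@@H](CNC[C@@H]2C)[C@H]1C
F6 | step 16 | (4R,4aS,6R,7S,7aR)-2,4,7-trimethyloctahydro-1H-cyclopenta[c]pyridin-6-ol | O[C@@H]1C[C@@H]2[C@@H](CN(C)C[C@@H]2C)[C@@H]1C
F7 | step 16 | (2E,6E)-2,6-dimethylocta-2,6-dienedioic bis(2,4,6-trichlorobenzoic) anhydride | O=C(OC(=O)/C=C(\C)CC/C=C(\C)C(=O)OC(=O)c1c(Cl)cc(Cl)cc1Cl)c1c(Cl)cc(Cl)cc1Cl
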